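The earlier runs and the new flask come from a simulation for substances that don't exist, and the scatter is random.

An order of 0.813 in the common concentration, read from two runs at one loading of J, carries this reckoning for the flask at 0.29 M.

the same everywhere: J 0.05 mol%
- maple: Z 0.14 M; Q 1.1 equiv; E 1.2 equiv; run made earlier
- oak: Z 0.22 M; Q 1.1 equiv; E 1.2 equiv; run made earlier
- flask: Z 0.29 M; Q 1.10 equiv; E 1.20 equiv; time 15 min

- maple (time / min: Z / %, D / %): 4.00: 92.7, 8.2; 8.00: 85.6, 14.4; 10.0: 82.3, 18.4; 15.0: 73.9, 26.9; 20.0: 65.6, 33.2
- oak (time / min: Z / %, D / %): 1.50: 96.4, 3.9; 5.00: 88.1, 13.2; 8.00: 79.6, 19.7; 12.0: 70.6, 29.7; 20.0: 54.4, 45.5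

(each reading ± 0.5 percentage points)

1. part of the Z that has reacted at 15 min
2. share of the unused Q that is free and not bound as QX, at 15 min

1. The main step alone. Take Z as clearing in first order, at a pace proportional to the concentration of J, which at a fixed loading follows the charge of Z. The pace is the logarithm of Z charged over Z left, divided by the time. After 20.0 min, maple gives 0.0211 min⁻¹. Oak gives 0.0304 min⁻¹. Scaling oak by the charge gives the flask 0.0401 min⁻¹, so this step puts 45.2% reacted at 15 min.

2. One more process. Oak's pace is 1.44 times maple's for 1.57 times the charge, so the pace grows with the order 0.813, below first order. The reckoned pace for the flask falls to 0.0381 min⁻¹, and the reckoned figure to 43.5%.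

3. The rest. The pace also creeps up along the maple run: the reading at 15.0 min gives 0.957 of the pace at 20.0 min, a ratio that carries the scatter of the readings. The flask's clearing rate, the pace of Z up to 15 min, is then 0.0364 min⁻¹. That gives 42.1% reacted as this reckoning's figure for the flask.

4. Free Q. The readings of Z and D do not show how much of Q is bound, so this reckoning commits to no figure for it.

The forecast puts 43% reacted and 65% free, and says of the second, “This is a guess”.

The flask gives 41.9% reacted and 99.7% free.

    QJ → X + G (k = 85.8 s⁻¹)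
    Ej → J + D (k = 5.62 s⁻¹)
    ZG → Ej (k = 6.34 s⁻¹)
    Q + X ⇌ QX, settled at all times (K = 1.60 M⁻¹)
    Z + G ⇌ ZG (K = 2.40 M⁻¹, k = 1240 M⁻¹ s⁻¹)
    E + X → EX (k = 0.305 M⁻¹ s⁻¹)
    Q + J ⇌ QJ (K = 0.479 M⁻¹, k = 11.9 M⁻¹ s⁻¹)

The clearing rate 0.0364 min⁻¹ gave 42.1% against the flask's 41.9%, and multiplied by 1.70 for a neighbour flask with 0.085 mol% of J it gives 60.5%, where that neighbour stands at 62.9%. In the flask at 15.0 min, QX is 5.08 × 10⁻⁴ M against 0.119 M of EX. At 6.86 min, ZG in the flask falls back 81 times faster than it goes on, and at 15.0 min ZG holds 12.2% of the catalyst charged.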